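Flavanone numbering is used for all ring atoms. The retrosynthesis removes the silyl group from O7 and cuts ring A at C8–C8a (6π-electrocyclisation) and C4a–C5 (alkyne coupling). It then cuts ring C at C2–C3 and O1–C8a (hetero-Diels–Alder reaction), and last the O–CH2 bond of the geranyl ether.
Ring C itself allows this order: without ring A, the six atoms O1–C2(aryl)–C3–C4(=O)–C4a=C8a are a 2-aryl-2,3-dihydropyran-4-one, which an aromatic aldehyde and a 1-methoxy-3-siloxybutadiene deliver in one operation.
Forward order: geranyl ether, ring C with C2, an iodide at C4a, C5–C8 attached as one siloxyenyne, semi-hydrogenation and closure of ring A, dehydrogenation, desilylation.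
C2 is the only stereocentre. A chiral titanium binaphtholate sets it as (S) when ring C forms, and no later step uses an enolising base, so neither the pyranone nor the flavanone can open by retro-oxa-Michael reaction.

Key step: step 2

Assumption: the (S)-configured binaphthol ligand is taken to direct the diene to the Si face of the aldehyde, as titanium binaphtholates do in related carbonyl additions; if the sense proves opposite, the equally available (R)-ligand is used and nothing else changes.

Step 1
Reactants: 1 4-hydroxybenzaldehyde; 2 geranyl bromide, (2E)-1-bromo-3,7-dimethylocta-2,6-diene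
Product: 3 4-(geranyloxy)benzaldehyde
Conditions: K2CO3, DMF, rt
Reagents that add atoms: none
Why: Williamson ether synthesis, in which the phenoxide of 1 displaces the primary allylic bromide of 2 by SN2, with O-alkylation favoured in the polar aprotic solvent and the E-alkene left untouched.

Step 2
Reactants: 3 4-(geranyloxy)benzaldehyde; 4 (E)-1-methoxy-3-(trimethylsilyloxy)buta-1,3-diene
Product: 6 (S)-2-[4-(geranyloxy)phenyl]-2,3-dihydro-4H-pyran-4-one, via silylated aldol adduct 5 (not isolated)
Conditions: Ti(OiPr)4 (10 mol %), (S)-5,5',6,6',7,7',8,8'-octahydro-1,1'-bi-2-naphthol (11 mol %), 4 Å molecular sieves, toluene, 0 °C; then TFA (0.2 equiv), CH2Cl2, 0 °C, brief; NaHCO3 quench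
Reagents that add atoms: none
Why: The titanium binaphtholate binds the aldehyde oxygen of 3, and the unsubstituted CH2 terminus of diene 4 attacks the carbonyl carbon in a Mukaiyama-type aldol addition (C2–C3); silyl transfer then releases the catalyst and leaves the open-chain adduct 5. Trifluoroacetic acid frees the C2 oxygen, which adds to the methoxy-bearing enone terminus and expels methanol (O1–C8a), so the overall change is the well-established catalytic asymmetric hetero-Diels–Alder reaction of a 1-alkoxy-3-siloxydiene with an aromatic aldehyde. Ring C closes by a 6-endo-trig addition–elimination, the stepwise counterpart of a [4+2] closure. The single stereocentre C2 is fixed in the C–C bond-forming event by the (S)-ligand, which shields the Re face so that the diene arrives at the Si face and C2 becomes (S). The step needs regioselectivity, which both oxygen donors of 4 secure by polarising the diene towards its CH2 terminus so that the aryl group ends up next to O1. It also needs chemoselectivity, which holds because the aldehyde is the only Lewis-basic electrophile, while the two trisubstituted geranyl alkenes ignore the catalyst and meet acid only briefly at 0 °C.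

Step 3
Reactants: 6 (S)-2-[4-(geranyloxy)phenyl]-2,3-dihydro-4H-pyran-4-one
Product: 7 (S)-2-[4-(geranyloxy)phenyl]-5-iodo-2,3-dihydro-4H-pyran-4-one
Conditions: I2 (1.5 equiv), pyridine/CH2Cl2 1:1, 0 °C to rt, dark; Na2S2O3 work-up
Reagents that add atoms: iodine, [I][I]
Why: Pyridine-mediated α-iodination of an enone, here an electrophilic substitution at the nucleophilic α-carbon of the vinylogous ester (pyranone C5, the future C4a) made irreversible by proton loss to pyridine, whereas iodine binds the geranyl alkenes only reversibly without an added nucleophile, and C2 is not touched.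

Step 4
Reactants: 8 but-3-yn-2-one
Product: 9 2-(tert-butyldimethylsilyloxy)but-1-en-3-yne
Conditions: TBSOTf, then Et3N, CH2Cl2, −78 to 0 °C
Reagents that add atoms: tert-butyldimethylsilyl triflate, CC(C)(C)[Si](C)(C)OS(=O)(=O)C(F)(F)F
Why: Soft enolisation with a silyl triflate and a tertiary amine converts the methyl ketone into its only possible silyl enol ether, and doing this on the achiral fragment spares the chiral pyranone any enolising conditions.

Step 5
Reactants: 7 (S)-2-[4-(geranyloxy)phenyl]-5-iodo-2,3-dihydro-4H-pyran-4-one; 9 2-(tert-butyldimethylsilyloxy)but-1-en-3-yne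
Product: 10 (S)-5-[3-(tert-butyldimethylsilyloxy)but-3-en-1-ynyl]-2-[4-(geranyloxy)phenyl]-2,3-dihydro-4H-pyran-4-one
Conditions: PdCl2(PPh3)2 (5 mol %), CuI (10 mol %), Et3N (3 equiv), degassed THF, 0 °C to rt
Reagents that add atoms: none
Why: Sonogashira coupling of an α-iodoenone with a terminal alkyne forms C4a–C5 at or below room temperature, is mild enough for the silyl enol ether, the hindered geranyl aryl ether and C2, and uses a tertiary amine that cannot add to C8a of the vinylogous ester.

Step 6
Reactants: 10 (S)-5-[3-(tert-butyldimethylsilyloxy)but-3-en-1-ynyl]-2-[4-(geranyloxy)phenyl]-2,3-dihydro-4H-pyran-4-one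
Product: 12 (2S)-7-(tert-butyldimethylsilyloxy)-2-[4-(geranyloxy)phenyl]-2,3,8,8a-tetrahydro-4H-chromen-4-one as a mixture of C8a epimers, via Z-triene 11 (not isolated)
Conditions: H2 (1 atm, one equivalent taken up), Pd/CaCO3 poisoned with Pb(OAc)2, quinoline, toluene, rt; filter; then 70 °C under argon
Reagents that add atoms: none
Why: Lindlar semi-hydrogenation adds hydrogen syn to the only alkyne and gives Z-triene 11, whose thermal disrotatory 6π-electrocyclisation (C8–C8a) is eased by the acceptor at C4a and the siloxy donor at C7; the new centre C8a forms without control relative to C2, which is harmless because step 7 flattens it.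

Step 7
Reactants: 12 (2S)-7-(tert-butyldimethylsilyloxy)-2-[4-(geranyloxy)phenyl]-2,3,8,8a-tetrahydro-4H-chromen-4-one
Product: 13 (S)-7-(tert-butyldimethylsilyloxy)-2-[4-(geranyloxy)phenyl]chroman-4-one
Conditions: DDQ (1.0 equiv), 2,4,6-collidine (2 equiv), dry CH2Cl2, −20 to 0 °C
Reagents that add atoms: none
Why: Quinone dehydrogenation of a cyclohexadiene, in which DDQ takes the C8a hydride to give a cation stabilised by both O1 and the C7 siloxy group and loss of a C8 proton completes ring A, while the collidine buffer, the single equivalent of oxidant and the low temperature hold back acid-induced departure of O1 and attack on the ether C–H bonds.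

Step 8
Reactants: 13 (S)-7-(tert-butyldimethylsilyloxy)-2-[4-(geranyloxy)phenyl]chroman-4-one
Product: 14 (S)-7-hydroxy-2-[4-(geranyloxy)phenyl]chroman-4-one, the target CNP0302343.1
Conditions: HF·pyridine, extra pyridine, THF, 0 °C; pH 6 buffer work-up
Reagents that add atoms: none
Why: Fluoride cleavage of an aryl silyl ether in a mildly acidic buffered medium frees the C7 phenol without basic conditions that would open ring C by retro-oxa-Michael reaction, so both the (S) centre and the acid-sensitive geranyl ether are kept.

Compound list
1 | 4-hydroxybenzaldehyde | O=Cc1ccc(O)cc1 | starting material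
2 | geranyl bromide, (2E)-1-bromo-3,7-dimethylocta-2,6-diene | CC(C)=CCC/C(C)=C/CBr | starting material
3 | 4-(geranyloxy)benzaldehyde | CC(C)=CCC/C(C)=C/COc1ccc(C=O)cc1 | intermediate
4 | (E)-1-methoxy-3-(trimethylsilyloxy)buta-1,3-diene | CO/C=C/C(=C)O[Si](C)(C)C | starting material
5 | (S,E)-5-[4-(geranyloxy)phenyl]-1-methoxy-5-(trimethylsilyloxy)pent-1-en-3-one | CC(C)=CCC/C(C)=C/COc1ccc([C@H](CC(=O)/C=C/OC)O[Si](C)(C)C)cc1 | intermediate
6 | (S)-2-[4-(geranyloxy)phenyl]-2,3-dihydro-4H-pyran-4-one | CC(C)=CCC/C(C)=C/COc1ccc([C@@H]2CC(=O)C=CO2)cc1 | intermediate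
7 | (S)-2-[4-(geranyloxy)phenyl]-5-iodo-2,3-dihydro-4H-pyran-4-one | CC(C)=CCC/C(C)=C/COc1ccc(cc1)[C@@H]1CC(=O)C(=CO1)I | intermediate
8 | but-3-yn-2-one | CC(=O)C#C | starting material
9 | 2-(tert-butyldimethylsilyloxy)but-1-en-3-yne | C=C(C#C)O[Si](C)(C)C(C)(C)C | intermediate
10 | (S)-5-[3-(tert-butyldimethylsilyloxy)but-3-en-1-ynyl]-2-[4-(geranyloxy)phenyl]-2,3-dihydro-4H-pyran-4-one | CC(C)=CCC/C(C)=C/COc1ccc([C@@H]2CC(=O)C(C#CC(=C)O[Si](C)(C)C(C)(C)C)=CO2)cc1 | intermediate
11 | (S)-5-[(1Z)-3-(tert-butyldimethylsilyloxy)buta-1,3-dienyl]-2-[4-(geranyloxy)phenyl]-2,3-dihydro-4H-pyran-4-one | CC(C)=CCC/C(C)=C/COc1ccc([C@@H]2CC(=O)C(/C=C\C(=C)O[Si](C)(C)C(C)(C)C)=CO2)cc1 | intermediate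
12 | (2S)-7-(tert-butyldimethylsilyloxy)-2-[4-(geranyloxy)phenyl]-2,3,8,8a-tetrahydro-4H-chromen-4-one, both C8a epimers | CC(C)=CCC/C(C)=C/COc1ccc([C@@H]2CC(=O)C3=CC=C(O[Si](C)(C)C(C)(C)C)CC3O2)cc1 | intermediate
13 | (S)-7-(tert-butyldimethylsilyloxy)-2-[4-(geranyloxy)phenyl]chroman-4-one | CC(C)=CCC/C(C)=C/COc1ccc([C@@H]2CC(=O)c3ccc(O[Si](C)(C)C(C)(C)C)cc3O2)cc1 | intermediate
14 | (S)-7-hydroxy-2-[4-(geranyloxy)phenyl]chroman-4-one | CC(C)=CCC/C(C)=C/COc1ccc([C@@H]2CC(=O)c3ccc(O)cc3O2)cc1 | target

Total steps: 8. Longest linear sequence: 7 (steps 1, 2, 3, 5, 6, 7, 8); step 4 is a one-step side branch.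

Steps most likely to fail

Step 6.
- Risk: Hydrogen uptake at the alkyne, which is flanked by two fully substituted carbons, may be sluggish. Over-reduction of the triene or of the enol ether alkene may set in before conversion is complete.
- Fallback: The reduction is moved ahead of the C4a–C5 bond formation and done by hydrometallation instead of hydrogenation. Setting out from enyne 9, radical hydrostannylation (Bu3SnH, Et3B, toluene, −78 °C, kinetic anti addition with tin at the terminal carbon) should give (Z)-tributyl[3-(tert-butyldimethylsilyloxy)buta-1,3-dien-1-yl]stannane F1. A Stille coupling of F1 with iodide 7 (PdCl2(PhCN)2, AsPh3, CuI, NMP, rt) then forms triene 11 with retention of alkene geometry and without hydrogen gas. Triene 11 closes on gentle warming, and the route is rejoined at 12.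

Step 7.
- Risk: Ionisation of the C8a–O1 bond by the acidic hydroquinone may compete with hydride abstraction and aromatise ring A with loss of the ring oxygen. Any surplus quinone may also abstract hydride from the p-alkoxybenzylic C2–H or from the allylic O–CH2 of the geranyl ether.
- Fallback: The cationic quinone oxidation is replaced by an organometallic one that uses up the silyl dienol ether itself. Setting out from 12, a Saegusa–Ito oxidation (Pd(OAc)2, 2,6-di-tert-butylpyridine, MeCN, rt, no phosphine, so that the zerovalent palladium formed does not ionise the hindered allylic ether) exchanges silicon for divalent palladium. β-Hydride elimination of the C8a hydrogen then gives (2S)-2-[4-(geranyloxy)phenyl]-2,3-dihydro-4H-chromene-4,7(8H)-dione F2. F2 tautomerises to the phenol, so the route is rejoined directly at 14 and step 8 is no longer needed.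

Step 2.
- Risk: Addition to the electron-rich aldehyde may be slow enough for an achiral silyl-cation-catalysed background reaction to erode the facial selectivity. The acid treatment may also begin to protonate the geranyl alkenes.
- Fallback: The same two bonds are formed under hydrogen-bond catalysis with a more reactive diene and without any protic acid. Setting out from 3, commercial (E)-1-(dimethylamino)-3-(tert-butyldimethylsilyloxy)buta-1,3-diene is used with the enantiomer of α,α,α',α'-tetra(1-naphthyl)-2,2-dimethyl-1,3-dioxolane-4,5-dimethanol that exposes the Si face (20 mol %, toluene, −40 °C). A concerted [4+2] cycloaddition should give (6S)-4-(tert-butyldimethylsilyloxy)-6-[4-(geranyloxy)phenyl]-N,N-dimethyl-5,6-dihydro-2H-pyran-2-amine F3. Acetyl chloride (CH2Cl2, −78 °C) then removes the amino and silyl groups, and the route is rejoined at 6.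

Further compounds
F1 | step 6 | (Z)-tributyl[3-(tert-butyldimethylsilyloxy)buta-1,3-dien-1-yl]stannane | C=C(O[Si](C)(C)C(C)(C)C)/C=C\[Sn](CCCC)(CCCC)CCCC
F2 | step 7 | (2S)-2-[4-(geranyloxy)phenyl]-2,3-dihydro-4H-chromene-4,7(8H)-dione | CC(C)=CCC/C(C)=C/COc1ccc([C@@H]2CC(=O)C3=C(O2)CC(=O)C=C3)cc1
F3 | step 2 | (6S)-4-(tert-butyldimethylsilyloxy)-6-[4-(geranyloxy)phenyl]-N,N-dimethyl-5,6-dihydro-2H-pyran-2-amine | CC(C)=CCC/C(C)=C/COc1ccc([C@@H]2CC(O[Si](C)(C)C(C)(C)C)=CC(N(C)C)O2)cc1
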